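The numbers in the tables are simulated on assumed constants; the scatter is artificial.

A small charge of solid D reaches L slowly, and E appears late. We want to know how many times the dissolved pool turns over in the asked time.

all flasks: D 20 mM
- dawn: L 0.54 equiv; run made earlier
- summer: L 1.2 equiv; run made earlier
- flask: L 0.800 equiv; time 3.0 d

- dawn (time / d: E / %): 0.250: 0.5; 0.417: 1.5; 0.625: 3.2; 1.04: 7.1; 1.67: 14.1; 3.00: 29.3
- summer (time / d: E / %): 0.208: 0.3; 0.625: 3.3; 1.04: 8.2; 1.67: 16.5; 2.50: 29.5; 3.00: 37.2

(standard deviation of a reading: 0.3 percentage points)

- given per volume of solution although it is solid: D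
- at the start none of D is in solution

- how much E there is at 3.0 d, in percent of the D charged
- the change that raises the amount of E at 3.0 d, in percent of the D charged most ("none" if none brings more than 2 percentage points) (Friday's / Tuesday's / Monday's / none)
- amount of E at 3.0 d, in percent of the D charged, after Friday's

- Friday's: doubling the dissolution coefficient of D, all else as stated
- Tuesday's: doubling the amount of L, all else as stated
- Monday's: doubling the solubility of D, all else as stated

1. First rung: the pool. Late in the summer run, E rises by 21 percentage points in 1.33 d, a steady 0.156 d⁻¹ as a fraction of the D charged. Drawn back, that line reaches zero at 0.610 d. We call this the fill time, the induction period in which we take the dissolved pool to rise to its level.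

2. Second rung: the asked time. 3.0 d holds 4.92 fill times, so we expect a filled pool and a nearly straight line in our flask.

3. Third rung: L. At 1.04 d the dawn run reads 7.1% against 8.2% in the summer run, so the two runs already differ there. The late line of the dawn run, drawn back the same way, reaches zero at 0.436 d, so the two runs give different fill times, and using the summer value for our flask is an assumption we make. By 3.00 d the summer run leads the dawn run by 7.9 points. Interpolating in the reciprocal of the L charge, we reckon 34.0%, and Tuesday's adds 4.8 points.

4. The changes. Monday's doubles the straight rate. If dissolution takes an equal share of the fill, which we assume, Friday's raises the rate by 1.33 and shortens the fill, giving 49.1%. Doubling gives more, so we choose Monday's.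

5. The forecast gave 34.2%, Monday's and 47%, holding that with Friday's “the lag only shortens”.

6. The flask gives 34.2%; Monday's brings 19 points, Friday's 14 points, reaching 48.4%.

    X ⇌ Z (K = 0.00270, k = 0.0274 h⁻¹)
    D ⇌ X, rate k2*(cs2 - [X]) while solid is left; crystals form when [X] > cs2 (solubility = 13.0 mM, k = 0.0238 h⁻¹)
    L + Z → E (k = 7700 M⁻¹ h⁻¹)
    Z ⇌ Q (K = 4.77, k = 20.8 h⁻¹)
    L + Q → J (k = 2810 M⁻¹ h⁻¹)

At 3.00 d, 48.5% of the L charge remains. The fill time, with the curve that rises toward the line, scales this result back to 13.5% at 1.50 d, where the flask holds 13.1%. For the same flask read at 20 h, it gives 5.41%, and that reading stands at 5.03%.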